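The cyclopentene (C9, C11, C12, C14, C8; locants defined below) is closed last through the C12–C14 bond, exploiting its C11=C12 alkene next to the ester-bearing quaternary C14, the retron of an ester enolate adding across an alkyne. The precursor is a δ-lactone whose C14 is a silyl ketene acetal cross-conjugated with the C13 exo-methylene and whose C9 carries a 1-propynyl group, axial on the lactone ring and 1,3 to C14. A gold-catalysed 5-endo-dig Conia-ene-type cyclisation forges C12–C14, creates quaternary C14 beside quaternary C8 and delivers the target directly. The tricyclic core comes from an asymmetric quinone Diels–Alder reaction, the C9–O bond from a Nicholas lactonisation.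

Key step: step 13

Locants used in all names: ring A = C1, C2, C3, C4, C5, C10; ring B = C5, C6, C7, C8, C9, C10; C19 = carbonyl carbon on C10 (γ-lactone to O6); C11, C12 and C14 close the cyclopentene on C9 and C8; C13 (bearing methylene C18) and C17 (carbonyl) complete the δ-lactone from C14 to O9; C15 = methyl ester carbon on C14. α is the face of H-5, β the face of C19.

Assumption: the Sm(OTf)3–pybox catalyst of step 2 is taken to give the (S)-configured ester-bearing ring-fusion carbon C10 with one enantiomer of the ligand, which is chosen by trial.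

Remark: C14 is formed as an epimer mixture in step 7 and is left undefined in the SMILES of 12–17; it becomes planar in 18 and is set in step 13.

Step 1
Reactants: 1 4-methylpent-1-en-3-one
Product: 2 tert-butyl(dimethyl)[(4-methylpenta-1,3-dien-3-yl)oxy]silane
Conditions: TBSOTf, Et3N, CH2Cl2, 0 °C
Reagents that add atoms: tert-butyldimethylsilyl trifluoromethanesulfonate, CC(C)(C)[Si](C)(C)OS(=O)(=O)C(F)(F)F
Why: Soft enolisation (silyl enol ether formation) can only involve the isopropyl methine, the single enolisable position, and so should give the 2-silyloxy diene whose dimethyl-substituted terminus is the nucleophilic end.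

Step 2
Reactants: 3 methyl 2,5-dihydroxybenzoate; 2 silyloxy diene
Product: 6 trans-fused Diels–Alder adduct (5α-H), via quinone ester 4 (not isolated), via cis-fused adduct 5 (not isolated)
Conditions: Ag2O, MgSO4, CH2Cl2, rt, filter; filtrate + 2, Sm(OTf)3 (10 mol %), Ph-pybox (11 mol %, the antipode that furnishes the 10S adduct 5), 4 Å MS, CH2Cl2, −78 → −30 °C; then DBU (0.2 equiv), rt
Reagents that add atoms: none
Why: Ag2O dehydrogenates the hydroquinone, the chiral Lewis acid-catalysed Diels–Alder reaction of the chelated quinone ester then joins the nucleophilic dimethyl-substituted diene terminus to the quinone CH carbon β to the keto ester (C4–C5 and C1–C10 bonds) with the catalyst-shielded face fixing C10, and DBU should epimerise C5 through the C6 enol to the more stable trans ring fusion.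

Step 3
Reactants: 6 trans-fused Diels–Alder adduct
Product: 7 4,4-dimethyl-3,9-dioxo-5α-decal-7-ene 19,6β-lactone
Conditions: NaBH4, CeCl3·7H2O, MeOH/CH2Cl2, −78 °C; then 1 M HCl, THF, rt
Reagents that add atoms: none
Why: Luche 1,2-reduction should take the less hindered C6 carbonyl from the α face (the β face is blocked by the axial ester and the 4β-methyl group), the 6β-alkoxide lactonises onto the 1,3-diaxial C19 ester, and the acidic work-up hydrolyses the silyl enol ether to the C3 ketone.

Step 4
Reactants: 7 enone lactone
Product: 8 3α-hydroxy-4,4,8α-trimethyl-9-oxo-5α-decalin 19,6β-lactone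
Conditions: K[BH(s-Bu)3] (2.3 equiv), THF, −78 °C; then MeI, −78 → 0 °C; aqueous work-up
Reagents that add atoms: iodomethane, CI
Why: The bulky hydride should attack the C3 ketone equatorially to give the axial 3α-alcohol and add in conjugate fashion to the enone, whose C9 carbonyl is shielded by quaternary C10, and the potassium enolate is then C-methylated (reductive alkylation), the C8 configuration formed here being erased in step 7.

Step 5
Reactants: 8 hydroxy keto lactone
Product: 9 3α-acetoxy-4,4,8α-trimethyl-9-oxo-5α-decalin 19,6β-lactone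
Conditions: Ac2O, DMAP, pyridine, rt
Reagents that add atoms: acetic anhydride, CC(=O)OC(C)=O
Why: DMAP-catalysed acylation of the secondary axial alcohol installs the acetate of the target and removes the free hydroxyl before the enolate chemistry.

Step 6
Reactants: 10 dimethyl mesaconate
Product: 11 dimethyl (2Z)-2-(bromomethyl)but-2-enedioate
Conditions: NBS, AIBN (cat.), PhCF3, reflux
Reagents that add atoms: N-bromosuccinimide, O=C1CCC(=O)N1Br
Why: Wohl–Ziegler radical bromination of the only allylic position should give the bromomethyl fumarate with the ester groups still trans.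

Step 7
Reactants: 9 acetoxy keto lactone; 11 dimethyl (2Z)-2-(bromomethyl)but-2-enedioate
Product: 12 keto diester with 8β-methyl and 8α-[1,2-bis(methoxycarbonyl)prop-2-enyl] groups
Conditions: KN(SiMe3)2 (1.1 equiv), THF, −78 °C; then 11, −78 °C; AcOH quench at −78 °C
Reagents that add atoms: none
Why: C8 is the only enolisable ketone position (the silylamide base does not deprotonate the acetate appreciably), and the tetrasubstituted enolate should attack the ester-bearing CH carbon of 11 with loss of bromide (SN2' addition–elimination) from the α face, anti to the lactone bridge, which sets C8 with the methyl group β.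

Step 8
Reactants: 12 keto diester
Product: 13 keto acid (C17 carboxylic acid, C15 methyl ester)
Conditions: Me3SnOH, ClCH2CH2Cl, 70 °C; 5% HCl work-up
Reagents that add atoms: trimethyltin hydroxide, C[Sn](C)(C)O
Why: Tin hydroxide-mediated ester cleavage should take the unhindered acrylate-type methyl ester (C17) selectively, the C15 ester on the neopentyl-type C14, the bridged lactone and the hindered acetate reacting much more slowly.

Step 9
Reactants: 13 keto acid
Product: 14 9β-hydroxy-9α-(prop-1-ynyl) acid
Conditions: 1-propynylmagnesium bromide (4 equiv), LaCl3·2LiCl, THF, 0 °C → rt; dilute HCl quench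
Reagents that add atoms: 1-propynylmagnesium bromide, CC#C[Mg]Br
Why: 1,2-Addition of the alkynylmagnesium reagent to the non-enolisable ketone (acid masked as its magnesium carboxylate) is expected from the α face, anti to the two flanking axial β substituents, and the C9 configuration does not matter because it is erased in step 10.

Step 10
Reactants: 14 hydroxy alkynyl acid
Product: 16 Co2(CO)6 complex of the 9α-O δ-lactone, via Co2(CO)6 complex of the hydroxy acid 15 (not isolated)
Conditions: Co2(CO)8, CH2Cl2, rt; then CF3CO2H, 0 °C
Reagents that add atoms: dicobalt octacarbonyl, O=C=[Co](=C=O)(=C=O)(=C=O)[Co](=C=O)(=C=O)(=C=O)=C=O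
Why: Nicholas reaction: acid ionises the cobalt-complexed tertiary propargylic alcohol to a cobalt-stabilised cation, which the α-tethered C17 acid should capture along the axial α trajectory (the β face is flanked by the axial 8β-methyl group and C19), giving the cis-fused δ-lactone with the 9α C–O bond whatever the C9 configuration of 14.

Step 11
Reactants: 16 cobalt-complexed lactone
Product: 17 9β-(prop-1-ynyl) δ-lactone with C13 exo-methylene and C14–H methyl ester
Conditions: (NH4)2Ce(NO3)6, acetone, −10 °C
Reagents that add atoms: none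
Why: Oxidative decomplexation with tetravalent cerium removes the cobalt carbonyl unit and should return the free alkyne without touching the new stereocentre.

Step 12
Reactants: 17 alkynyl lactone
Product: 18 silyl ketene acetal of the C15 ester
Conditions: TBSOTf, Et3N, CH2Cl2, 0 °C
Reagents that add atoms: tert-butyldimethylsilyl trifluoromethanesulfonate, CC(C)(C)[Si](C)(C)OS(=O)(=O)C(F)(F)F
Why: Soft enolisation of the ester at C14, whose α-H is activated by the adjacent C13=C18 double bond, should give the silyl ketene acetal and leave the less acidic acetate untouched.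

Step 13
Reactants: 18 silyl ketene acetal
Product: 19 target
Conditions: Ph3PAuNTf2 (5 mol %), i-PrOH (2 equiv), CH2Cl2, 0 °C → rt
Reagents that add atoms: none
Why: Cationic monovalent gold binds the C11≡C12 triple bond and the ketene acetal carbon C14 attacks C12 anti to gold; the silyloxycarbenium ion then passes its silyl group to i-PrOH and the vinyl–gold bond at C11 is protonated, so the methyl ester returns and C11 receives H. The closest known reaction type is the gold-catalysed 5-endo-dig carbocyclisation of silyl enol ethers onto alkynes (Conia-ene type). The cyclopentene closes in the 5-endo-dig mode with respect to the alkyne, bridging the 1,3-related axial positions C9 and C14 of the δ-lactone to a 2-oxabicyclo[3.2.1]octene. The only new stereocentre, C14, is fixed by the ring: the propynyl group is axial on one face of the lactone ring and only that face of the planar ketene acetal can reach C12, which leaves the ester exo. The step needs α- over γ-reactivity of the dienyl ketene acetal and attack at C12 rather than C11. γ-Attack through C18 would put a bridgehead double bond at C13 and attack at C11 would give a cyclobutane, so both should be disfavoured by strain.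

Compound list
1 | 4-methylpent-1-en-3-one (isopropyl vinyl ketone) | C=CC(=O)C(C)C | starting material
2 | tert-butyl(dimethyl)[(4-methylpenta-1,3-dien-3-yl)oxy]silane | C=CC(O[Si](C)(C)C(C)(C)C)=C(C)C | intermediate
3 | methyl 2,5-dihydroxybenzoate | COC(=O)c1cc(O)ccc1O | starting material
4 | methyl 3,6-dioxocyclohexa-1,4-diene-1-carboxylate (quinone ester) | COC(=O)C1=CC(=O)C=CC1=O | intermediate
5 | cis-fused adduct: methyl (10S)-3-(tert-butyldimethylsilyloxy)-4,4-dimethyl-6,9-dioxodecalin-2,7-diene-10-carboxylate, H-5 cis to the ester (5β-H) | COC(=O)[C@@]12CC=C(O[Si](C)(C)C(C)(C)C)C(C)(C)[C@@H]1C(=O)C=CC2=O | intermediate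
6 | trans-fused adduct: C5 epimer of 5 (5α-H, ester β) | COC(=O)[C@@]12CC=C(O[Si](C)(C)C(C)(C)C)C(C)(C)[C@H]1C(=O)C=CC2=O | intermediate
7 | 4,4-dimethyl-3,9-dioxo-5α-decal-7-ene 19,6β-lactone | O=C1C=C[C@@H]2OC(=O)[C@]13CCC(=O)C(C)(C)[C@@H]23 | intermediate
8 | 3α-hydroxy-4,4,8α-trimethyl-9-oxo-5α-decalin 19,6β-lactone | O=C1[C@@H](C)C[C@@H]2OC(=O)[C@]13CC[C@H](O)C(C)(C)[C@@H]23 | intermediate
9 | 3α-acetoxy-4,4,8α-trimethyl-9-oxo-5α-decalin 19,6β-lactone | O=C1[C@@H](C)C[C@@H]2OC(=O)[C@]13CC[C@H](OC(C)=O)C(C)(C)[C@@H]23 | intermediate
10 | dimethyl mesaconate, dimethyl (2E)-2-methylbut-2-enedioate | COC(=O)/C=C(\C)C(=O)OC | starting material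
11 | dimethyl (2Z)-2-(bromomethyl)but-2-enedioate (ester groups trans) | COC(=O)/C=C(\CBr)C(=O)OC | intermediate
12 | 3α-acetoxy-9-oxo 19,6β-lactone with 8β-methyl and 8α-[1,2-bis(methoxycarbonyl)prop-2-enyl] groups (C14 epimers) | O=C1[C@@](C)(C(C(=O)OC)C(=C)C(=O)OC)C[C@@H]2OC(=O)[C@]13CC[C@H](OC(C)=O)C(C)(C)[C@@H]23 | intermediate
13 | keto acid: C17 carboxylic acid of 12, C15 methyl ester retained | O=C1[C@@](C)(C(C(=O)OC)C(=C)C(=O)O)C[C@@H]2OC(=O)[C@]13CC[C@H](OC(C)=O)C(C)(C)[C@@H]23 | intermediate
14 | 9β-hydroxy-9α-(prop-1-ynyl) acid (expected major C9 epimer) | CC#C[C@@]1(O)[C@@](C)(C(C(=O)OC)C(=C)C(=O)O)C[C@@H]2OC(=O)[C@]13CC[C@H](OC(C)=O)C(C)(C)[C@@H]23 | intermediate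
15 | Co2(CO)6 complex of the alkyne of 14 | CC45C6([Co]4(=C=O)(=C=O)(=C=O)[Co]56(=C=O)(=C=O)=C=O)[C@@]1(O)[C@@](C)(C(C(=O)OC)C(=C)C(=O)O)C[C@@H]2OC(=O)[C@]13CC[C@H](OC(C)=O)C(C)(C)[C@@H]23 | intermediate
16 | Co2(CO)6 complex of the δ-lactone (O9 α, complexed propynyl β) | C=C1C(=O)O[C@@]2(C45C6(C)[Co]4(=C=O)(=C=O)(=C=O)[Co]56(=C=O)(=C=O)=C=O)[C@@](C)(C1C(=O)OC)C[C@@H]1OC(=O)[C@]23CC[C@H](OC(C)=O)C(C)(C)[C@@H]13 | intermediate
17 | δ-lactone O9(α)–C17(=O)–C13(=CH2)–C14H(CO2Me)–C8, 9β-(prop-1-ynyl), 8β-methyl, 3α-acetoxy, 19,6β-lactone | C=C1C(=O)O[C@@]2(C#CC)[C@@](C)(C1C(=O)OC)C[C@@H]1OC(=O)[C@]23CC[C@H](OC(C)=O)C(C)(C)[C@@H]13 | intermediate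
18 | silyl ketene acetal of 17: C14=C15(OMe)(OTBS), alkene geometry not controlled | C=C1C(=O)O[C@@]2(C#CC)[C@@](C)(C1=C(OC)O[Si](C)(C)C(C)(C)C)C[C@@H]1OC(=O)[C@]23CC[C@H](OC(C)=O)C(C)(C)[C@@H]13 | intermediate
19 | target | C=C1C(=O)O[C@@]23C=C(C)[C@]1(C(=O)OC)[C@@]2(C)C[C@@H]1OC(=O)[C@]32CC[C@H](OC(C)=O)C(C)(C)[C@@H]12 | target

Total step count: 13. Longest linear sequence: 12 steps (from 1: steps 1, 2, 3, 4, 5, 7, 8, 9, 10, 11, 12, 13).

Steps most likely to fail

Step 13. Protodesilylation of the ketene acetal may outrun C–C bond formation, or the π-bound alkyne may not be reached by C14 across the lactone ring. The fallback closes the same bond by a palladium-catalysed intramolecular α-alkenylation of the ester and sets out from 17. Trans-hydrosilylation (Et3SiH, [Cp*Ru(MeCN)3]PF6, CH2Cl2) should place silicon on the distal carbon C12 and give the (Z)-vinylsilane F1. Iododesilylation with N-iodosuccinimide in (CF3)2CHOH, with retention, gives the (Z)-vinyl iodide F2. Pd(PPh3)4 and KOPh in THF at 65 °C then couple the C14 dienolate with the vinyl iodide (oxidative addition to zerovalent palladium, six-membered palladacycle, reductive elimination; γ-coupling is disfavoured by the bridgehead alkene it would need), and the route is rejoined at 19.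

Step 2. The dimethyl-substituted diene terminus may react too slowly with the catalyst-bound quinone, so that conjugate addition followed by aromatisation, or loss of facial control, takes over. The fallback moves the asymmetric induction to a covalently bound auxiliary and sets out from 3. Transesterification with (−)-8-phenylmenthol (Bu2SnO cat., toluene, reflux) gives 8-phenylmenthyl 2,5-dihydroxybenzoate F3, and Ag2O gives the quinone ester F4. ZnCl2-promoted cycloaddition with 2, with the phenyl ring shielding one face of the chelated quinone ester, gives the cis adduct F5. DBU epimerises this at C5 to the trans adduct F6, which is purified as a single diastereomer by crystallisation (the antipodal auxiliary is used if the other diastereomer prevails). Luche reduction and acid-mediated lactonisation as in step 3 expel the auxiliary and rejoin the route at 7.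

Step 7. Direct displacement at the bromomethyl carbon or O-alkylation may compete with the conjugate addition–elimination pathway at the hindered enolate. The fallback makes the C8–C14 bond by a Michael addition that offers no second electrophilic site and adds the methylene afterwards; it sets out from 9. The potassium enolate (KN(SiMe3)2, THF, −78 °C) adds to the known acceptor dimethyl 2-(diethoxyphosphoryl)but-2-enedioate at its ester-bearing CH carbon, from the α face, to give the phosphonate F7. Horner–Wadsworth–Emmons olefination with paraformaldehyde (K2CO3, THF, rt) then gives 12.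

Further compounds
F1 | step 13 | 9β-[(Z)-2-(triethylsilyl)prop-1-enyl] analogue of 17 | C=C1C(=O)O[C@@]2(/C=C(/C)[Si](CC)(CC)CC)[C@@](C)(C1C(=O)OC)C[C@@H]1OC(=O)[C@]23CC[C@H](OC(C)=O)C(C)(C)[C@@H]13
F2 | step 13 | 9β-[(Z)-2-iodoprop-1-enyl] analogue of 17 | C=C1C(=O)O[C@@]2(/C=C(/C)I)[C@@](C)(C1C(=O)OC)C[C@@H]1OC(=O)[C@]23CC[C@H](OC(C)=O)C(C)(C)[C@@H]13
F3 | step 2 | (1R,2S,5R)-5-methyl-2-(2-phenylpropan-2-yl)cyclohexyl 2,5-dihydroxybenzoate | C[C@@H]1CC[C@H]([C@@H](C1)OC(=O)c1cc(O)ccc1O)C(C)(C)c1ccccc1
F4 | step 2 | (1R,2S,5R)-5-methyl-2-(2-phenylpropan-2-yl)cyclohexyl 3,6-dioxocyclohexa-1,4-diene-1-carboxylate | C[C@@H]1CC[C@H]([C@@H](C1)OC(=O)C1=CC(=O)C=CC1=O)C(C)(C)c1ccccc1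
F5 | step 2 | 8-phenylmenthyl ester analogue of cis adduct 5 | C[C@@H]1CC[C@H]([C@@H](C1)OC(=O)[C@@]23CC=C(O[Si](C)(C)C(C)(C)C)C(C)(C)[C@@H]2C(=O)C=CC3=O)C(C)(C)c1ccccc1
F6 | step 2 | 8-phenylmenthyl ester analogue of trans adduct 6 | C[C@@H]1CC[C@H]([C@@H](C1)OC(=O)[C@@]23CC=C(O[Si](C)(C)C(C)(C)C)C(C)(C)[C@H]2C(=O)C=CC3=O)C(C)(C)c1ccccc1
F7 | step 7 | 3α-acetoxy-9-oxo 19,6β-lactone with 8β-methyl and 8α-[2-(diethoxyphosphoryl)-1,2-bis(methoxycarbonyl)ethyl] groups | O=C1[C@@](C)(C(C(=O)OC)C(C(=O)OC)P(=O)(OCC)OCC)C[C@@H]2OC(=O)[C@]13CC[C@H](OC(C)=O)C(C)(C)[C@@H]23
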